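**Strategy.** The cis-decalin (ring A: C1–C5/C10; ring B: C5–C10) is disconnected at C5–C10 and C6–C7. The feature exploited is ring B, whose vicinal oxygenated carbons C8/C9 lie between C7 and C10 next to the methyl-bearing quaternary C5 and a C4 that can be a carbonyl: a C8=C9 enediol diether that a 2,3-dioxygenated diene and a methacryloyl dienophile deliver. One intramolecular Diels–Alder reaction closes rings A and B and sets C5 and C10 from the purchased C3 centre. The precursor is an acyclic (R)-α-silyloxy methacryloyl ketone linked through two methylenes to a (Z)-3-(4-methoxybenzyloxy)-2-silyloxy-1,3-diene. C4 methylenation/directed hydrogenation, C7 isopropenylation, C3 acylation and PMB removal finish the target.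

Key step: step 10

Remark (conventions): bicyclic compounds carry eremophilane locants (methyls on C4 and C5, isopropenyl on C7, C8 carbonyl); β is the face of the C5 methyl; "decal" = decalin; TBS = tert-butyldimethylsilyl, TES = triethylsilyl, PMB = 4-methoxybenzyl.

Remark (reading of the target): the SMILES corresponds to (3R,4R,5R,7R,9R,10S) with a (2E,4R) side chain bearing a (Z)-2-methylbut-2-enoate (angelate), i.e. 3α-acyloxy, 4β,5β-dimethyl, 7β-isopropenyl, 9β-hydroxy, 10β-H. In the preferred cis-decalin conformer every substituent except the C5 methyl is equatorial.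

**Route**

Step 1
Reactants: 1 methyl (R)-glycidate; 2 vinylmagnesium bromide
Product: 3 methyl (2R)-2-hydroxypent-4-enoate
Conditions: CuBr·SMe2 (10 mol %), THF, −78 → −40 °C; aq NH4Cl
Reagents that add atoms: none
Why: Copper-catalysed Grignard opening (SN2) of the terminal epoxide at its CH2 carbon outpaces addition to the ester at low temperature; the C2–O bond is untouched, so the (R) centre, the future C3, is carried over unchanged.

Step 2
Reactants: 3 methyl (2R)-2-hydroxypent-4-enoate
Product: 4 methyl (2R)-2-(tert-butyldimethylsilyloxy)pent-4-enoate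
Conditions: TBSCl, imidazole, DMF, rt
Reagents that add atoms: tert-butyldimethylsilyl chloride, CC(C)(C)[Si](C)(C)Cl
Why: Routine silylation of a secondary alcohol with silyl chloride/imidazole; no stereocentre is affected.

Step 3
Reactants: 4 methyl (2R)-2-(tert-butyldimethylsilyloxy)pent-4-enoate
Product: 5 (2R)-2-(tert-butyldimethylsilyloxy)-N-methoxy-N-methylpent-4-enamide
Conditions: MeNH(OMe)·HCl, iPrMgCl, THF, −20 → 0 °C
Reagents that add atoms: N,O-dimethylhydroxylamine hydrochloride, CNOC.Cl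
Why: Aminolysis of the ester by the chloromagnesium amide of N,O-dimethylhydroxylamine (Weinreb amide synthesis) is fast below 0 °C and is not expected to epimerise the α-silyloxy centre.

Step 4
Reactants: 5 (2R)-2-(tert-butyldimethylsilyloxy)-N-methoxy-N-methylpent-4-enamide
Product: 7 (2R)-2-(tert-butyldimethylsilyloxy)-5-hydroxy-N-methoxy-N-methylpentanamide, via B-alkyl-9-BBN adduct 6 (not isolated)
Conditions: 9-BBN, THF, 0 °C → rt; then H2O2, aq NaOH, 0 °C
Reagents that add atoms: hydrogen peroxide, OO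
Why: Hydroboration–oxidation: 9-BBN adds anti-Markovnikov to the terminal alkene and ignores the tertiary amide, and oxidation of the C–B bond gives the primary alcohol.

Step 5
Reactants: 7 (2R)-2-(tert-butyldimethylsilyloxy)-5-hydroxy-N-methoxy-N-methylpentanamide
Product: 8 (2R)-2-(tert-butyldimethylsilyloxy)-N-methoxy-N-methyl-5-oxopentanamide
Conditions: TEMPO (10 mol %), PhI(OAc)2, CH2Cl2, rt
Reagents that add atoms: none
Why: Oxoammonium (TEMPO) oxidation of the primary alcohol stops at the aldehyde under near-neutral conditions that spare the silyl ether and the Weinreb amide.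

Step 6
Reactants: 9 dimethyl (1-diazo-2-oxopropyl)phosphonate; 10 4-methoxybenzyl alcohol
Product: 11 dimethyl [1-(4-methoxybenzyloxy)-2-oxopropyl]phosphonate (racemic)
Conditions: Rh2(OAc)4 (1 mol %), toluene, 80 °C
Reagents that add atoms: none
Why: Rhodium-carbenoid O–H insertion of the diazo ketophosphonate into the primary alcohol installs the future C9 oxygen with its PMB group in one step.

Step 7
Reactants: 8 (2R)-2-(tert-butyldimethylsilyloxy)-N-methoxy-N-methyl-5-oxopentanamide; 11 dimethyl [1-(4-methoxybenzyloxy)-2-oxopropyl]phosphonate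
Product: 12 (2R,5Z)-2-(tert-butyldimethylsilyloxy)-N-methoxy-6-(4-methoxybenzyloxy)-N-methyl-7-oxooct-5-enamide
Conditions: LiCl, DBU, MeCN, 0 °C → rt
Reagents that add atoms: none
Why: Horner–Wadsworth–Emmons olefination with LiCl/amine activation; the stabilised α-alkoxy ketophosphonate adds reversibly and should give mainly the thermodynamically preferred (Z)-enol ether (chain trans to the acetyl group, as the cycloaddition requires), any (E)-isomer being removed by chromatography, and the mild base leaves C2 of the amide untouched.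

Step 8
Reactants: 12 (2R,5Z)-2-(tert-butyldimethylsilyloxy)-N-methoxy-6-(4-methoxybenzyloxy)-N-methyl-7-oxooct-5-enamide
Product: 13 (2R,5Z)-2,7-bis(tert-butyldimethylsilyloxy)-N-methoxy-6-(4-methoxybenzyloxy)-N-methylocta-5,7-dienamide
Conditions: TBSOTf, Et3N, CH2Cl2, −78 → 0 °C
Reagents that add atoms: tert-butyldimethylsilyl trifluoromethanesulfonate, CC(C)(C)[Si](C)(C)OS(=O)(=O)C(F)(F)F
Why: Soft enolisation (silyl triflate/amine) of the methyl ketone gives the cross-conjugated 2-silyloxy diene, while the Weinreb amide is not enolised under these conditions, so the α-silyloxy centre and the (Z)-enol ether geometry are preserved.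

Step 9
Reactants: 13 (2R,5Z)-2,7-bis(tert-butyldimethylsilyloxy)-N-methoxy-6-(4-methoxybenzyloxy)-N-methylocta-5,7-dienamide; 14 isopropenylmagnesium bromide
Product: 16 (4R,7Z)-4,9-bis(tert-butyldimethylsilyloxy)-8-(4-methoxybenzyloxy)-2-methyldeca-1,7,9-trien-3-one, via magnesium hemiaminal 15 (not isolated)
Conditions: THF, −20 → 0 °C; cold aq NH4Cl
Reagents that add atoms: none
Why: Weinreb ketone synthesis: the chelated tetrahedral adduct prevents over-addition and releases the enone only on cold neutral quench, the silyl dienol ether is inert to the Grignard reagent, and unmasking the enone last keeps it away from every basic or nucleophilic step.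

Step 10
Reactants: 16 (4R,7Z)-4,9-bis(tert-butyldimethylsilyloxy)-8-(4-methoxybenzyloxy)-2-methyldeca-1,7,9-trien-3-one
Product: 17 (3R,5S,10S)-3,8-bis(TBS-oxy)-9-(PMB-oxy)-5-methyl-cis-decal-8-en-4-one (3α-OTBS; 5β-CH3; 10β-H)
Conditions: toluene (0.01 M), BHT (cat.), Et3N (cat.), 110 °C, base-washed sealed vessel
Reagents that add atoms: none
Why: Concerted, asynchronous thermal [4+2] cycloaddition in which the ketone-activated methacryloyl C5=C6 adds suprafacially across the electron-rich s-cis diene C10=C9–C8=C7 to form C5–C10 and C6–C7, the closest known reaction type being the intramolecular Diels–Alder reaction of 2-methyl-1,7,9-decatrien-3-ones, which gives angularly methylated cis-octalones. Ring B closes as the new cyclohexene of the cycloaddition (its C8=C9 bond is the former central bond of the diene), and ring A closes in the fused type 1 mode as the six-membered ring spanned by the four-atom tether C4–C3–C2–C1. C5 and C10 are set together by the endo arrangement of the tether carbonyl under the diene with the methyl group outside, which, with the tether trans to C8 on the (Z)-enol ether, puts 5-CH3 and 10-H cis. Their absolute sense follows from C3: in the chair-like forming ring A the silyloxy group takes the equatorial site, anti to the pseudo-axial C5 methyl, whereas the opposite diene face would force a 1,3-diaxial OSi/CH3 contact, so (3R) should lead to 5β-CH3/10β-H. The step needs endo and facial selectivity, secured by the in-tether ketone and the bulky C3 substituent, and regiochemistry, fixed by the tether; acid-free, radical-inhibited conditions protect the two enol ethers and the enone.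

Step 11
Reactants: 17 (3R,5S,10S)-3,8-bis(TBS-oxy)-9-(PMB-oxy)-5-methyl-cis-decal-8-en-4-one
Product: 18 (3R,5S,10S)-3,8-bis(TBS-oxy)-9-(PMB-oxy)-5-methyl-4-methylene-cis-decal-8-ene
Conditions: Cp2TiMe2 (3 equiv), toluene/THF, 70 °C, dark
Reagents that add atoms: dimethyltitanocene, C[Ti+2]C.c1cc[cH-]c1.c1cc[cH-]c1
Why: Petasis methylenation: the non-basic titanium methylidene generated thermally from Cp2TiMe2 olefinates hindered, enolisable ketones without epimerising C3 and does not touch enol ethers, and C8 is still masked so that C4 is the only carbonyl group.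

Step 12
Reactants: 18 (3R,5S,10S)-3,8-bis(TBS-oxy)-9-(PMB-oxy)-5-methyl-4-methylene-cis-decal-8-ene
Product: 19 (3R,5S,9R,10S)-3-hydroxy-9-(PMB-oxy)-5-methyl-4-methylene-cis-decalin-8-one (3α-OH; 9β-OPMB)
Conditions: Bu4NF, THF, 0 °C → rt
Reagents that add atoms: none
Why: Fluoride-induced desilylation frees the 3α-alcohol and the C8 enolate, whose protonation at C9 from the axial direction, backed by base equilibration of the resulting α-alkoxy ketone, should give the equatorial 9β-ether, the epimer free of the 1,3-diaxial contact with the C5–C4 bond.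

Step 13
Reactants: 19 (3R,5S,9R,10S)-3-hydroxy-9-(PMB-oxy)-5-methyl-4-methylene-cis-decalin-8-one
Product: 20 (3R,4R,5R,9R,10S)-3-hydroxy-9-(PMB-oxy)-4,5-dimethyl-cis-decalin-8-one (4β-CH3)
Conditions: [Ir(cod)(PCy3)(py)]PF6 (5 mol %), H2 (1 atm), CH2Cl2, 0 °C → rt
Reagents that add atoms: none
Why: Hydroxyl-directed homogeneous hydrogenation: the cationic iridium catalyst bound to the 3α-hydroxyl delivers H2 to the α face of the exocyclic alkene, so the new methyl group becomes β (trans to the hydroxyl and cis to the C5 methyl, 4R), while the PMB ether and the ketone are inert.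

Step 14
Reactants: 20 (3R,4R,5R,9R,10S)-3-hydroxy-9-(PMB-oxy)-4,5-dimethyl-cis-decalin-8-one
Product: 21 (3R,4R,5R,9R,10S)-9-(PMB-oxy)-4,5-dimethyl-3-(TES-oxy)-cis-decalin-8-one
Conditions: TESCl, imidazole, DMF, 0 °C → rt
Reagents that add atoms: chlorotriethylsilane, CC[Si](Cl)(CC)CC
Why: Routine silylation; the temporary triethylsilyl ether protects 3-OH during enolate formation and dehydration and can later be removed without touching the PMB ether.

Step 15
Reactants: 21 (3R,4R,5R,9R,10S)-9-(PMB-oxy)-4,5-dimethyl-3-(TES-oxy)-cis-decalin-8-one; 22 acetone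
Product: 25 (3R,4R,5R,7R,9R,10S)-7-(2-hydroxypropan-2-yl)-9-(PMB-oxy)-4,5-dimethyl-3-(TES-oxy)-cis-decalin-8-one (7β), via lithium enolate 23 (not isolated), via chlorozinc enolate 24 (not isolated)
Conditions: LiN(iPr)2, THF, −78 °C; ZnCl2; then acetone, −78 → −40 °C; aq NH4Cl
Reagents that add atoms: none
Why: Kinetic deprotonation of the α-alkoxy ketone takes place at the C7 methylene and not at the hindered alkoxy-bearing C9 methine, and aldol addition of the zinc enolate to acetone gives the ketol in which the bulky hydroxypropyl group should occupy the equatorial 7β position (7R), the centre being adjustable through the reversible aldol and enolisation.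

Step 16
Reactants: 25 (3R,4R,5R,7R,9R,10S)-7-(2-hydroxypropan-2-yl)-9-(PMB-oxy)-4,5-dimethyl-3-(TES-oxy)-cis-decalin-8-one
Product: 26 (3R,4R,5R,7R,9R,10S)-7-isopropenyl-9-(PMB-oxy)-4,5-dimethyl-3-(TES-oxy)-cis-decalin-8-one
Conditions: SOCl2, pyridine, CH2Cl2, −30 → 0 °C
Reagents that add atoms: none
Why: Dehydration of the tertiary alcohol through its chlorosulfite with pyridine (E2) should remove one of the six unhindered methyl hydrogens faster than the ring C7–H, giving the non-conjugated isopropenyl ketone under kinetic control without disturbing C7 at 0 °C.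

Step 17
Reactants: 26 (3R,4R,5R,7R,9R,10S)-7-isopropenyl-9-(PMB-oxy)-4,5-dimethyl-3-(TES-oxy)-cis-decalin-8-one
Product: 27 (3R,4R,5R,7R,9R,10S)-3-hydroxy-7-isopropenyl-9-(PMB-oxy)-4,5-dimethyl-cis-decalin-8-one
Conditions: HF·pyridine, pyridine, THF, 0 °C → rt
Reagents that add atoms: none
Why: Pyridine-buffered HF cleaves the triethylsilyl ether under conditions mild enough to leave the β,γ-unsaturated ketone, its α-centres and the PMB ether unchanged.

Step 18
Reactants: 28 methyl (R)-2-hydroxybutanoate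
Product: 29 methyl (R)-2-(tert-butyldimethylsilyloxy)butanoate
Conditions: TBSCl, imidazole, DMF, rt
Reagents that add atoms: tert-butyldimethylsilyl chloride, CC(C)(C)[Si](C)(C)Cl
Why: Routine silylation of the secondary alcohol; the (R) centre is untouched.

Step 19
Reactants: 29 methyl (R)-2-(tert-butyldimethylsilyloxy)butanoate; 30 tert-butyl (triphenylphosphoranylidene)acetate
Product: 32 tert-butyl (2E,4R)-4-(tert-butyldimethylsilyloxy)hex-2-enoate, via silyloxy aldehyde 31 (not isolated)
Conditions: iBu2AlH, CH2Cl2, −78 °C; MeOH; then 30, −78 °C → rt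
Reagents that add atoms: none
Why: Partial reduction of the ester at −78 °C gives the aluminium hemiacetal, which releases the aldehyde on warming in the presence of the stabilised ylide, so that Wittig olefination furnishes the (E)-enoate without isolation of the epimerisable α-silyloxy aldehyde.

Step 20
Reactants: 32 tert-butyl (2E,4R)-4-(tert-butyldimethylsilyloxy)hex-2-enoate
Product: 33 tert-butyl (2E,4R)-4-hydroxyhex-2-enoate
Conditions: HF·pyridine, THF, 0 °C → rt
Reagents that add atoms: none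
Why: Acidic fluoride desilylation leaves the tert-butyl ester intact, and the (E)-geometry precludes lactonisation of the γ-hydroxy ester.

Step 21
Reactants: 33 tert-butyl (2E,4R)-4-hydroxyhex-2-enoate; 34 angelic acid
Product: 36 tert-butyl (2E,4R)-4-[(Z)-2-methylbut-2-enoyloxy]hex-2-enoate, via angeloyl mixed anhydride 35 (not isolated)
Conditions: 34, 2,4,6-Cl3C6H2COCl, Et3N, toluene, rt; then 33, 80 °C
Reagents that add atoms: none
Why: Mixed-anhydride esterification (Yamaguchi type, run without DMAP) is the established way to acylate alcohols with angelic acid without (Z)→(E) isomerisation to the tiglate; the carbinol C–O bond is not broken, so (R) is retained.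

Step 22
Reactants: 36 tert-butyl (2E,4R)-4-[(Z)-2-methylbut-2-enoyloxy]hex-2-enoate
Product: 37 (2E,4R)-4-[(Z)-2-methylbut-2-enoyloxy]hex-2-enoic acid
Conditions: CF3CO2H, CH2Cl2, 0 °C → rt
Reagents that add atoms: none
Why: Acidolysis of the tert-butyl ester with loss of isobutene leaves the angelate and the conjugated acid untouched.

Step 23
Reactants: 27 (3R,4R,5R,7R,9R,10S)-3-hydroxy-7-isopropenyl-9-(PMB-oxy)-4,5-dimethyl-cis-decalin-8-one; 37 (2E,4R)-4-[(Z)-2-methylbut-2-enoyloxy]hex-2-enoic acid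
Product: 39 (3R,4R,5R,7R,9R,10S)-7-isopropenyl-9-(PMB-oxy)-4,5-dimethyl-8-oxo-cis-decalin-3-yl (2E,4R)-4-[(Z)-2-methylbut-2-enoyloxy]hex-2-enoate, via enoyl mixed anhydride 38 (not isolated)
Conditions: 37, 2,4,6-Cl3C6H2COCl, Et3N, THF, 0 °C; then 27, DMAP, toluene, 0 °C → rt
Reagents that add atoms: none
Why: Yamaguchi esterification: DMAP transfers the enoyl group of the mixed anhydride to the equatorial 3α-hydroxyl with retention at C3 (the C3–O bond is not broken), while the PMB-protected ketol and the isopropenyl group do not react at or below room temperature.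

Step 24
Reactants: 39 (3R,4R,5R,7R,9R,10S)-7-isopropenyl-9-(PMB-oxy)-4,5-dimethyl-8-oxo-cis-decalin-3-yl (2E,4R)-4-[(Z)-2-methylbut-2-enoyloxy]hex-2-enoate
Product: 40 CNP0190706.1 [(3R,4R,5R,7R,9R,10S)-9-hydroxy-7-isopropenyl-4,5-dimethyl-8-oxo-cis-decalin-3-yl (2E,4R)-4-[(Z)-2-methylbut-2-enoyloxy]hex-2-enoate]
Conditions: DDQ, CH2Cl2/pH 7 buffer, 0 °C → rt
Reagents that add atoms: none
Why: Oxidative cleavage of the PMB ether by DDQ (benzylic hydride abstraction, then hydrolysis) in buffered medium frees the 9β-hydroxyl without affecting the alkenes, the esters or the centres next to the ketone.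

**Compound list**

1 | methyl (R)-glycidate | COC(=O)[C@H]1CO1 | starting material
2 | vinylmagnesium bromide | C=C[Mg]Br | starting material
3 | methyl (2R)-2-hydroxypent-4-enoate | COC(=O)[C@H](O)CC=C | intermediate
4 | methyl (2R)-2-(tert-butyldimethylsilyloxy)pent-4-enoate | COC(=O)[C@H](O[Si](C)(C)C(C)(C)C)CC=C | intermediate
5 | (2R)-2-(tert-butyldimethylsilyloxy)-N-methoxy-N-methylpent-4-enamide | CON(C)C(=O)[C@H](O[Si](C)(C)C(C)(C)C)CC=C | intermediate
6 | B-alkyl-9-BBN adduct of 5, boron on C5 (formed in situ) | CON(C)C(=O)[C@H](O[Si](C)(C)C(C)(C)C)CCCB1C2CCCC1CCC2 | intermediate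
7 | (2R)-2-(tert-butyldimethylsilyloxy)-5-hydroxy-N-methoxy-N-methylpentanamide | CON(C)C(=O)[C@H](O[Si](C)(C)C(C)(C)C)CCCO | intermediate
8 | (2R)-2-(tert-butyldimethylsilyloxy)-N-methoxy-N-methyl-5-oxopentanamide | CON(C)C(=O)[C@H](O[Si](C)(C)C(C)(C)C)CCC=O | intermediate
9 | dimethyl (1-diazo-2-oxopropyl)phosphonate | COP(=O)(OC)C(=[N+]=[N-])C(C)=O | starting material
10 | 4-methoxybenzyl alcohol | COc1ccc(CO)cc1 | starting material
11 | dimethyl [1-(4-methoxybenzyloxy)-2-oxopropyl]phosphonate (racemic) | COP(=O)(OC)C(OCc1ccc(OC)cc1)C(C)=O | intermediate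
12 | (2R,5Z)-2-(tert-butyldimethylsilyloxy)-N-methoxy-6-(4-methoxybenzyloxy)-N-methyl-7-oxooct-5-enamide | CON(C)C(=O)[C@H](O[Si](C)(C)C(C)(C)C)CC/C=C(OCc1ccc(OC)cc1)/C(C)=O | intermediate
13 | (2R,5Z)-2,7-bis(tert-butyldimethylsilyloxy)-N-methoxy-6-(4-methoxybenzyloxy)-N-methylocta-5,7-dienamide | CON(C)C(=O)[C@H](O[Si](C)(C)C(C)(C)C)CC/C=C(OCc1ccc(OC)cc1)/C(O[Si](C)(C)C(C)(C)C)=C | intermediate
14 | isopropenylmagnesium bromide | C=C(C)[Mg]Br | starting material
15 | bromomagnesium hemiaminal from 13 and 14, tetrahedral adduct (formed in situ) | C=C(C)C(O[Mg]Br)(N(C)OC)[C@H](O[Si](C)(C)C(C)(C)C)CC/C=C(OCc1ccc(OC)cc1)/C(O[Si](C)(C)C(C)(C)C)=C | intermediate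
16 | (4R,7Z)-4,9-bis(tert-butyldimethylsilyloxy)-8-(4-methoxybenzyloxy)-2-methyldeca-1,7,9-trien-3-one | C=C(C)C(=O)[C@H](O[Si](C)(C)C(C)(C)C)CC/C=C(OCc1ccc(OC)cc1)/C(O[Si](C)(C)C(C)(C)C)=C | intermediate
17 | (3R,5S,10S)-3,8-bis(TBS-oxy)-9-(PMB-oxy)-5-methyl-cis-decal-8-en-4-one (3α-OTBS, 5β-CH3, 10β-H) | C1C[C@@]2(C)[C@H](CC[C@@H](O[Si](C)(C)C(C)(C)C)C2=O)C(OCc3ccc(OC)cc3)=C1O[Si](C)(C)C(C)(C)C | intermediate
18 | (3R,5S,10S)-3,8-bis(TBS-oxy)-9-(PMB-oxy)-5-methyl-4-methylene-cis-decal-8-ene | C1C[C@@]2(C)[C@H](CC[C@@H](O[Si](C)(C)C(C)(C)C)C2=C)C(OCc3ccc(OC)cc3)=C1O[Si](C)(C)C(C)(C)C | intermediate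
19 | (3R,5S,9R,10S)-3-hydroxy-9-(PMB-oxy)-5-methyl-4-methylene-cis-decalin-8-one (3α-OH, 9β-OPMB) | C1C[C@@]2(C)[C@H](CC[C@@H](O)C2=C)[C@@H](OCc3ccc(OC)cc3)C1=O | intermediate
20 | (3R,4R,5R,9R,10S)-3-hydroxy-9-(PMB-oxy)-4,5-dimethyl-cis-decalin-8-one (4β,5β-dimethyl) | C1C[C@@]2(C)[C@H](CC[C@@H](O)[C@@H]2C)[C@@H](OCc3ccc(OC)cc3)C1=O | intermediate
21 | (3R,4R,5R,9R,10S)-9-(PMB-oxy)-4,5-dimethyl-3-(TES-oxy)-cis-decalin-8-one | C1C[C@@]2(C)[C@H](CC[C@@H](O[Si](CC)(CC)CC)[C@@H]2C)[C@@H](OCc3ccc(OC)cc3)C1=O | intermediate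
22 | acetone | CC(C)=O | starting material
23 | lithium C7=C8 enolate of 21 (formed in situ) | [Li]OC1=CC[C@@]2(C)[C@H](CC[C@@H](O[Si](CC)(CC)CC)[C@@H]2C)[C@H]1OCc3ccc(OC)cc3 | intermediate
24 | chlorozinc C7=C8 enolate of 21 (formed in situ) | Cl[Zn]OC1=CC[C@@]2(C)[C@H](CC[C@@H](O[Si](CC)(CC)CC)[C@@H]2C)[C@H]1OCc3ccc(OC)cc3 | intermediate
25 | (3R,4R,5R,7R,9R,10S)-7-(2-hydroxypropan-2-yl)-9-(PMB-oxy)-4,5-dimethyl-3-(TES-oxy)-cis-decalin-8-one (7β) | CC(C)(O)[C@H]1C[C@@]2(C)[C@H](CC[C@@H](O[Si](CC)(CC)CC)[C@@H]2C)[C@@H](OCc3ccc(OC)cc3)C1=O | intermediate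
26 | (3R,4R,5R,7R,9R,10S)-7-isopropenyl-9-(PMB-oxy)-4,5-dimethyl-3-(TES-oxy)-cis-decalin-8-one | C=C(C)[C@H]1C[C@@]2(C)[C@H](CC[C@@H](O[Si](CC)(CC)CC)[C@@H]2C)[C@@H](OCc3ccc(OC)cc3)C1=O | intermediate
27 | (3R,4R,5R,7R,9R,10S)-3-hydroxy-7-isopropenyl-9-(PMB-oxy)-4,5-dimethyl-cis-decalin-8-one | C=C(C)[C@H]1C[C@@]2(C)[C@H](CC[C@@H](O)[C@@H]2C)[C@@H](OCc3ccc(OC)cc3)C1=O | intermediate
28 | methyl (R)-2-hydroxybutanoate | CC[C@@H](O)C(=O)OC | starting material
29 | methyl (R)-2-(tert-butyldimethylsilyloxy)butanoate | CC[C@@H](O[Si](C)(C)C(C)(C)C)C(=O)OC | intermediate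
30 | tert-butyl (triphenylphosphoranylidene)acetate | CC(C)(C)OC(=O)C=P(c1ccccc1)(c1ccccc1)c1ccccc1 | starting material
31 | (R)-2-(tert-butyldimethylsilyloxy)butanal (formed in situ) | CC[C@@H](O[Si](C)(C)C(C)(C)C)C=O | intermediate
32 | tert-butyl (2E,4R)-4-(tert-butyldimethylsilyloxy)hex-2-enoate | CC[C@@H](O[Si](C)(C)C(C)(C)C)/C=C/C(=O)OC(C)(C)C | intermediate
33 | tert-butyl (2E,4R)-4-hydroxyhex-2-enoate | CC[C@@H](O)/C=C/C(=O)OC(C)(C)C | intermediate
34 | angelic acid, (Z)-2-methylbut-2-enoic acid | C/C=C(/C)C(=O)O | starting material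
35 | angelic 2,4,6-trichlorobenzoic anhydride (formed in situ) | C/C=C(/C)C(=O)OC(=O)c1c(Cl)cc(Cl)cc1Cl | intermediate
36 | tert-butyl (2E,4R)-4-[(Z)-2-methylbut-2-enoyloxy]hex-2-enoate | CC[C@@H](OC(=O)/C(C)=C\C)/C=C/C(=O)OC(C)(C)C | intermediate
37 | (2E,4R)-4-[(Z)-2-methylbut-2-enoyloxy]hex-2-enoic acid | CC[C@@H](OC(=O)/C(C)=C\C)/C=C/C(=O)O | intermediate
38 | mixed anhydride of 37 with 2,4,6-trichlorobenzoic acid (formed in situ) | CC[C@@H](OC(=O)/C(C)=C\C)/C=C/C(=O)OC(=O)c1c(Cl)cc(Cl)cc1Cl | intermediate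
39 | 9-O-PMB ether of the target: (3R,4R,5R,7R,9R,10S)-7-isopropenyl-9-(PMB-oxy)-4,5-dimethyl-8-oxo-cis-decalin-3-yl (2E,4R)-4-[(Z)-2-methylbut-2-enoyloxy]hex-2-enoate | C=C(C)[C@H]1C[C@@]2(C)[C@H](CC[C@@H](OC(=O)/C=C/[C@@H](CC)OC(=O)/C(C)=C\C)[C@@H]2C)[C@@H](OCc3ccc(OC)cc3)C1=O | intermediate
40 | CNP0190706.1 | C=C(C)[C@H]1C[C@@]2(C)[C@H](CC[C@@H](OC(=O)/C=C/[C@@H](CC)OC(=O)/C(C)=C\C)[C@@H]2C)[C@@H](O)C1=O | target

**Step count**

Total: 24 steps. Longest linear sequence: 18 steps (steps 1–5, 7–17, 23, 24); step 6 and steps 18–22 are side branches.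

**Steps most likely to fail**

Step 10 (cycloaddition). The doubly oxygenated diene may lose a silyl group or isomerise before it cyclises, or the C9 alkoxy substituent may erode endo and facial selectivity. The fallback sets out from aldehyde 8 and rejoins the route at hydroxy ketone 19; it leaves the C9 oxygen out of the diene and introduces it after ring formation.
- Olefination of 8 with commercial dimethyl (2-oxopropyl)phosphonate (LiCl, DBU) should give (2R,5E)-2-(TBS-oxy)-N-methoxy-N-methyl-7-oxooct-5-enamide F1.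
- Et3SiOTf/Et3N converts it into the 2-silyloxy diene (2R,5E)-2-(TBS-oxy)-N-methoxy-N-methyl-7-(TES-oxy)octa-5,7-dienamide F2.
- CH2=C(CH3)MgBr gives (4R,7E)-4-(TBS-oxy)-2-methyl-9-(TES-oxy)deca-1,7,9-trien-3-one F3, a plain 2-silyloxy-diene substrate of the well-established kind.
- Heating in toluene should give (3R,5S,10R)-3-(TBS-oxy)-5-methyl-8-(TES-oxy)-cis-decal-8-en-4-one F4.
- Cp2TiMe2 gives (3R,5S,10R)-3-(TBS-oxy)-5-methyl-4-methylene-8-(TES-oxy)-cis-decal-8-ene F5.
- Rubottom oxidation (mCPBA, NaHCO3, then dilute AcOH) of the silyl enol ether, which is far more electron-rich than the exocyclic alkene, gives (3R,5S,9R,10S)-3-(TBS-oxy)-9-hydroxy-5-methyl-4-methylene-cis-decalin-8-one F6.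
- 4-Methoxybenzyl trichloroacetimidate with catalytic camphorsulfonic acid gives (3R,5S,9R,10S)-3-(TBS-oxy)-9-(PMB-oxy)-5-methyl-4-methylene-cis-decalin-8-one F7.
- Bu4NF, which also equilibrates C9 to the equatorial epimer, returns 19.

Step 16 (dehydration). Elimination may run toward C7 and give the conjugated isopropylidene ketone, or C7 may epimerise. The fallback sets out from ketol 25 and rejoins at 26. The elimination is deliberately driven into conjugation (SOCl2/pyridine, then DBU in CH2Cl2) to give (3R,4R,5R,9R,10S)-9-(PMB-oxy)-4,5-dimethyl-7-(propan-2-ylidene)-3-(TES-oxy)-cis-decalin-8-one F8. Its extended potassium dienolate (KOtBu, THF/tBuOH) is then quenched into cold aqueous AcOH. Kinetic protonation at the α-carbon C7, the classical deconjugation of alkylidene ketones, should move the double bond into the isopropenyl position; axial protonation places that group equatorial (7β). Unchanged F8 can be recycled.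

Step 11 (methylenation). The C4 ketone, flanked by the quaternary C5 and the silyloxy-bearing C3, may react slowly, and forcing could degrade the enol ethers. The fallback sets out from 17 and rejoins at 18 by Peterson olefination. Me3SiCH2Li/CeCl3 in THF at −78 °C (organocerium addition suppresses enolisation and tolerates hindered ketones) should give (3R,5S,10S)-3,8-bis(TBS-oxy)-9-(PMB-oxy)-5-methyl-4-[(trimethylsilyl)methyl]-cis-decal-8-en-4-ol F9. KH in THF then effects syn-elimination to 18 under basic, acid-free conditions that both enol ethers tolerate.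

**Further compounds**

F1 | step 10 | (2R,5E)-2-(TBS-oxy)-N-methoxy-N-methyl-7-oxooct-5-enamide | CON(C)C(=O)[C@H](O[Si](C)(C)C(C)(C)C)CC/C=C/C(C)=O
F2 | step 10 | (2R,5E)-2-(TBS-oxy)-N-methoxy-N-methyl-7-(TES-oxy)octa-5,7-dienamide | CON(C)C(=O)[C@H](O[Si](C)(C)C(C)(C)C)CC/C=C/C(O[Si](CC)(CC)CC)=C
F3 | step 10 | (4R,7E)-4-(TBS-oxy)-2-methyl-9-(TES-oxy)deca-1,7,9-trien-3-one | C=C(C)C(=O)[C@H](O[Si](C)(C)C(C)(C)C)CC/C=C/C(O[Si](CC)(CC)CC)=C
F4 | step 10 | (3R,5S,10R)-3-(TBS-oxy)-5-methyl-8-(TES-oxy)-cis-decal-8-en-4-one | C1C[C@@]2(C)[C@H](CC[C@@H](O[Si](C)(C)C(C)(C)C)C2=O)C=C1O[Si](CC)(CC)CC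
F5 | step 10 | (3R,5S,10R)-3-(TBS-oxy)-5-methyl-4-methylene-8-(TES-oxy)-cis-decal-8-ene | C1C[C@@]2(C)[C@H](CC[C@@H](O[Si](C)(C)C(C)(C)C)C2=C)C=C1O[Si](CC)(CC)CC
F6 | step 10 | (3R,5S,9R,10S)-3-(TBS-oxy)-9-hydroxy-5-methyl-4-methylene-cis-decalin-8-one | C1C[C@@]2(C)[C@H](CC[C@@H](O[Si](C)(C)C(C)(C)C)C2=C)[C@@H](O)C1=O
F7 | step 10 | (3R,5S,9R,10S)-3-(TBS-oxy)-9-(PMB-oxy)-5-methyl-4-methylene-cis-decalin-8-one | C1C[C@@]2(C)[C@H](CC[C@@H](O[Si](C)(C)C(C)(C)C)C2=C)[C@@H](OCc3ccc(OC)cc3)C1=O
F8 | step 16 | (3R,4R,5R,9R,10S)-9-(PMB-oxy)-4,5-dimethyl-7-(propan-2-ylidene)-3-(TES-oxy)-cis-decalin-8-one | CC(C)=C1C[C@@]2(C)[C@H](CC[C@@H](O[Si](CC)(CC)CC)[C@@H]2C)[C@@H](OCc3ccc(OC)cc3)C1=O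
F9 | step 11 | (3R,5S,10S)-3,8-bis(TBS-oxy)-9-(PMB-oxy)-5-methyl-4-[(trimethylsilyl)methyl]-cis-decal-8-en-4-ol (C4 epimers) | C1C[C@@]2(C)[C@H](CC[C@@H](O[Si](C)(C)C(C)(C)C)C2(O)C[Si](C)(C)C)C(OCc3ccc(OC)cc3)=C1O[Si](C)(C)C(C)(C)C
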